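**Plan**

- Retrosynthesis: ring C is opened at O1–C2 and C2–C3 (one carbon from DMF-DMA); then C3–C4 (benzyl Grignard carrying ring B) and C4–C4a (formyl carbon) are cut, leaving a pentasubstituted phenol.
- Ring A of that phenol is cut at C8a–C8, C6–C7 and C4a–C8a into a 3-alkoxy-2-prenylcyclobutenone and a chiral siloxyalkyne. This is possible because ring A is a hexasubstituted benzene whose three oxygens (O1, O5, O7) alternate with C4a, the C6 prenyl group and the C8 hydroxyalkenyl chain, which is the pattern a vinylketene–ynol ether benzannulation delivers.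
- Forward: siloxyalkyne (steps 1–3) and cyclobutenone (steps 4–6); ring A by benzannulation (step 7); ortho-formylation, addition of the ring-B benzyl Grignard and oxidation (steps 8–12); ring C by DMF-DMA (step 13); deprotection (steps 14–15).
- Stereochemistry: the only stereocentre, the (S)-carbinol of the C8 chain, is set in step 1 by chiral phosphoric acid catalysed propargylation of methacrolein and carried as a TBS ether.
- Protecting groups: O5 is carried as an isopropyl ether, which BCl3 removes at −78 °C with peri-carbonyl assistance (milder than an ethyl ether would allow beside a prenyl group). O7, O4′ and the carbinol are silyl ethers removed together by fluoride.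

Key step: step 7

Assumption: (S)-TRIP is taken as the catalyst enantiomer that sends the allenylboronate to the Si face of methacrolein and so gives the (S)-alcohol, by analogy with aryl and alkenyl aldehydes; if the sense were opposite, (R)-TRIP would be used and nothing else changes.

**Step 1**
Reactants: 1 methacrolein; 2 allenylboronic acid pinacol ester
Product: 4 (S)-2-methylhex-1-en-5-yn-3-ol, via boronate ester 3 (not isolated)
Conditions: (S)-TRIP (10 mol %), 4 Å MS, PhMe, −20 °C; aq. NaHCO3
Reagents that add atoms: none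
Why: Chiral phosphoric acid catalysed propargylation of an aldehyde with an allenylboronate (SE2′ through a six-membered chair transition state with the acid bound to the boronate oxygen and the formyl hydrogen) should give the homopropargylic alcohol, the catalyst pocket selecting the Si face and setting the (S)-carbinol.

**Step 2**
Reactants: 4 (S)-2-methylhex-1-en-5-yn-3-ol
Product: 5 (S)-tert-butyldimethyl[(2-methylhex-1-en-5-yn-3-yl)oxy]silane
Conditions: TBSCl, imidazole, DMF, rt
Reagents that add atoms: tert-butyldimethylsilyl chloride, CC(C)(C)[Si](C)(C)Cl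
Why: Standard silylation of a secondary alcohol that does not touch the stereocentre; the TBS ether should withstand the lithium, thermal, Grignard and low-temperature BCl3 steps and leave with fluoride at the end.

**Step 3**
Reactants: 5 (S)-tert-butyldimethyl[(2-methylhex-1-en-5-yn-3-yl)oxy]silane
Product: 8 (S)-4-(tert-butyldimethylsilyloxy)-5-methyl-1-(triisopropylsilyloxy)hex-5-en-1-yne, via lithium acetylide 6 (not isolated), via lithium ynolate 7 (not isolated)
Conditions: LiHMDS, t-BuOOH, THF, −78 → 0 °C; then TIPSOTf, −78 °C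
Reagents that add atoms: tert-butyl hydroperoxide, CC(C)(C)OO; triisopropylsilyl trifluoromethanesulfonate, CC(C)[Si](OS(=O)(=O)C(F)(F)F)(C(C)C)C(C)C
Why: Julia-type oxidation of a lithium acetylide by lithium tert-butyl peroxide gives the lithium ynolate, which the bulky silyl triflate should trap on oxygen to give the siloxyalkyne, the alkene and allylic silyl ether being inert.

**Step 4**
Reactants: 9 propan-2-ol; 10 trichloroethylene; 11 prenyl bromide (1-bromo-3-methylbut-2-ene)
Product: 14 1-isopropoxy-5-methylhex-4-en-1-yne, via dichlorovinyl ether 12 (not isolated), via lithium isopropoxyacetylide 13 (not isolated)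
Conditions: KH, THF, 0 °C; 10, −50 °C → rt; n-BuLi (2.4 equiv), −78 → −40 °C; 11, HMPA, −78 °C → rt
Reagents that add atoms: none
Why: Greene ynol ether synthesis, in which the alkoxide adds to dichloroacetylene formed in situ, n-BuLi converts the dichlorovinyl ether into the lithium alkoxyacetylide by elimination and Cl/Li exchange, and the acetylide is alkylated at the primary carbon of the allylic bromide (SN2).

**Step 5**
Reactants: 14 1-isopropoxy-5-methylhex-4-en-1-yne
Product: 15 4,4-dichloro-3-isopropoxy-2-(3-methylbut-2-en-1-yl)cyclobut-2-en-1-one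
Conditions: Cl3CCOCl, Zn–Cu, Et2O–DME, 0 °C → rt
Reagents that add atoms: trichloroacetyl chloride, O=C(Cl)C(Cl)(Cl)Cl
Why: [2+2] cycloaddition of dichloroketene (zinc dehalogenation of the acid chloride, DME binding the zinc chloride) with the ynol ether should join the ketene carbonyl carbon to the alkyne carbon remote from oxygen, the electron-rich alkyne reacting ahead of the trisubstituted alkene.

**Step 6**
Reactants: 15 4,4-dichloro-3-isopropoxy-2-(3-methylbut-2-en-1-yl)cyclobut-2-en-1-one
Product: 17 3-isopropoxy-2-(3-methylbut-2-en-1-yl)cyclobut-2-en-1-one, via monochlorocyclobutenone 16 (not isolated)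
Conditions: Zn, AcOH, TMEDA, EtOH, 0 °C
Reagents that add atoms: none
Why: Buffered zinc reduction of an α,α-dichloro ketone removes the two chlorines in turn and should leave the vinylogous ester and the alkene untouched.

**Step 7**
Reactants: 17 3-isopropoxy-2-(3-methylbut-2-en-1-yl)cyclobut-2-en-1-one; 8 (S)-4-(tert-butyldimethylsilyloxy)-5-methyl-1-(triisopropylsilyloxy)hex-5-en-1-yne
Product: 22 (S)-2-[2-(tert-butyldimethylsilyloxy)-3-methylbut-3-en-1-yl]-5-isopropoxy-4-(3-methylbut-2-en-1-yl)-3-(triisopropylsilyloxy)phenol, via vinylketene 18 (not isolated), via vinylcyclobutenone 19 (not isolated), via dienylketene 20 (not isolated), via cyclohexadienone 21 (not isolated)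
Conditions: PhMe, 80 → 110 °C, sealed vessel (17 in slight excess)
Reagents that add atoms: none
Why: Heating opens 17 by 4π electrocyclic ring opening to the (1-isopropoxyvinyl)ketene 18, whose ketene C=C adds [2+2] to 8 with the ketene carbonyl carbon bonding to the alkyne carbon remote from oxygen (bonds C8a–C8 and C6–C7) to give 19. Intermediate 19 opens reversibly to dienylketene 20, which closes ring A by a thermally allowed disrotatory 6π electrocyclisation (all-carbon six-membered ring, bond C4a–C8a), and dienone 21 tautomerises irreversibly to the phenol. The closest known reaction type is the Danheiser benzannulation of cyclobutenones with trialkylsiloxyalkynes to resorcinol monosilyl ethers. No stereocentre is formed, and the (S)-silyloxy carbinol sits two atoms from the alkyne, has no acidic neighbour and should pass through unchanged. The step needs a single regiochemistry in the ketene–alkyne cycloaddition, which the polarisation of the siloxyalkyne (nucleophilic carbon β to oxygen) against the electrophilic ketene carbon secures, and the ynol ether should react far ahead of the prenyl and isopropenyl double bonds. Because the vinylogous-ester character of 17 may slow the first ring opening, the temperature is raised in stages; the free phenol that emerges is the future O1, already distinguished from silylated O7 and alkylated O5.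

**Step 8**
Reactants: 22 the phenol from step 7
Product: 24 (S)-3-[2-(tert-butyldimethylsilyloxy)-3-methylbut-3-en-1-yl]-2-hydroxy-6-isopropoxy-5-(3-methylbut-2-en-1-yl)-4-(triisopropylsilyloxy)benzaldehyde, via hydroxymethylphenol 23 (not isolated)
Conditions: MgCl2, Et3N, (CH2O)n, THF, reflux; aq. NH4Cl
Reagents that add atoms: paraformaldehyde (as formaldehyde), C=O
Why: Magnesium-mediated ortho-formylation of a phenol (Casnati–Skattebøl), in which the magnesium phenoxide delivers formaldehyde to the only free ring position and a second formaldehyde oxidises the benzylic alkoxide by hydride transfer, under conditions that silyl ethers and alkenes tolerate.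

**Step 9**
Reactants: 25 4-(tert-butyldimethylsilyloxy)benzaldehyde
Product: 26 [4-(tert-butyldimethylsilyloxy)phenyl]methanol
Conditions: NaBH4, THF–MeOH, 0 °C
Reagents that add atoms: none
Why: Borohydride reduction of an aromatic aldehyde, brief and cold so that the aryl silyl ether is kept.

**Step 10**
Reactants: 26 [4-(tert-butyldimethylsilyloxy)phenyl]methanol
Product: 27 tert-butyl[4-(chloromethyl)phenoxy]dimethylsilane
Conditions: PPh3, NCS, CH2Cl2, 0 °C → rt
Reagents that add atoms: N-chlorosuccinimide, O=C1CCC(=O)N1Cl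
Why: Appel-type chlorination of a benzylic alcohol through an alkoxyphosphonium chloride under neutral conditions, which the silyl ether should survive.

**Step 11**
Reactants: 24 the salicylaldehyde from step 8; 27 tert-butyl[4-(chloromethyl)phenoxy]dimethylsilane
Product: 29 1-{3-[(S)-2-(tert-butyldimethylsilyloxy)-3-methylbut-3-en-1-yl]-2-hydroxy-6-isopropoxy-5-(3-methylbut-2-en-1-yl)-4-(triisopropylsilyloxy)phenyl}-2-[4-(tert-butyldimethylsilyloxy)phenyl]ethan-1-ol (both epimers at the new carbinol), via benzylmagnesium chloride 28 (not isolated)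
Conditions: 27, Mg, Et2O, 0 °C → rt (slow addition); then 24, THF, −78 → 0 °C (2.3 equiv of 28); aq. NH4Cl
Reagents that add atoms: none
Why: Grignard addition to an aldehyde, the first equivalent deprotonating the phenol and the second adding to the formyl group; the new carbinol centre needs no control because the next step removes it.

**Step 12**
Reactants: 29 the benzylic alcohol from step 11 (used crude)
Product: 30 (S)-1-{3-[2-(tert-butyldimethylsilyloxy)-3-methylbut-3-en-1-yl]-2-hydroxy-6-isopropoxy-5-(3-methylbut-2-en-1-yl)-4-(triisopropylsilyloxy)phenyl}-2-[4-(tert-butyldimethylsilyloxy)phenyl]ethan-1-one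
Conditions: activated MnO2 (excess), CH2Cl2, rt
Reagents that add atoms: none
Why: Manganese dioxide oxidation of a benzylic alcohol to the aryl ketone is selective in the presence of a phenol, isolated alkenes and silyl ethers, and the product is stabilised by the hydrogen bond to the ortho hydroxyl.

**Step 13**
Reactants: 30 the 2-hydroxydeoxybenzoin from step 12
Product: 32 (S)-8-[2-(tert-butyldimethylsilyloxy)-3-methylbut-3-en-1-yl]-3-[4-(tert-butyldimethylsilyloxy)phenyl]-5-isopropoxy-6-(3-methylbut-2-en-1-yl)-7-(triisopropylsilyloxy)-4H-chromen-4-one, via enaminone 31 (not isolated)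
Conditions: DMF-DMA, PhMe, 80 °C
Reagents that add atoms: N,N-dimethylformamide dimethyl acetal, COC(OC)N(C)C
Why: Deoxybenzoin route to isoflavones, in which condensation at the doubly activated methylene gives the enaminone and the ortho phenol adds to its β-carbon with loss of dimethylamine, closing the pyranone (bonds C2–C3 and O1–C2).

**Step 14**
Reactants: 32 the protected isoflavone from step 13
Product: 34 (S)-8-[2-(tert-butyldimethylsilyloxy)-3-methylbut-3-en-1-yl]-3-[4-(tert-butyldimethylsilyloxy)phenyl]-5-hydroxy-6-(3-methylbut-2-en-1-yl)-7-(triisopropylsilyloxy)-4H-chromen-4-one, via dichloroboron chelate 33 (not isolated)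
Conditions: BCl3 (1.5 equiv), CH2Cl2, −78 °C; cold aq. NaHCO3
Reagents that add atoms: none
Why: Chelation-assisted dealkylation, in which BCl3 bound between the C4 carbonyl and O5 expels the secondary alkyl group as 2-chloropropane; the low temperature, the absence of any free hydroxyl and the buffered quench should spare the prenyl group and the silyl ethers.

**Step 15**
Reactants: 34 the 5-hydroxyisoflavone from step 14
Product: 35 (S)-5,7-dihydroxy-8-(2-hydroxy-3-methylbut-3-en-1-yl)-3-(4-hydroxyphenyl)-6-(3-methylbut-2-en-1-yl)-4H-chromen-4-one (target)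
Conditions: TBAF, AcOH (1:1), THF, 0 °C → rt
Reagents that add atoms: none
Why: Fluoride cleavage of the two aryl silyl ethers and the secondary TBS ether, buffered with acetic acid so that the pyranone is not exposed to strongly basic phenoxide or hydroxide; the stereocentre is not involved.

**Compound list**

1 | methacrolein | C=C(C)C=O | starting material
2 | allenylboronic acid pinacol ester | C=C=CB1OC(C)(C)C(C)(C)O1 | starting material
3 | (S)-2-[(2-methylhex-1-en-5-yn-3-yl)oxy]-4,4,5,5-tetramethyl-1,3,2-dioxaborolane | C=C(C)[C@@H](OB1OC(C)(C)C(C)(C)O1)CC#C | intermediate (not isolated)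
4 | (S)-2-methylhex-1-en-5-yn-3-ol | C=C(C)[C@@H](O)CC#C | intermediate
5 | (S)-tert-butyldimethyl[(2-methylhex-1-en-5-yn-3-yl)oxy]silane | C=C(C)[C@@H](O[Si](C)(C)C(C)(C)C)CC#C | intermediate
6 | lithium acetylide of 5 | C=C(C)[C@@H](O[Si](C)(C)C(C)(C)C)CC#C[Li] | intermediate (not isolated)
7 | lithium (S)-4-(tert-butyldimethylsilyloxy)-5-methylhex-5-en-1-yn-1-olate | C=C(C)[C@@H](O[Si](C)(C)C(C)(C)C)CC#CO[Li] | intermediate (not isolated)
8 | (S)-4-(tert-butyldimethylsilyloxy)-5-methyl-1-(triisopropylsilyloxy)hex-5-en-1-yne | C=C(C)[C@@H](O[Si](C)(C)C(C)(C)C)CC#CO[Si](C(C)C)(C(C)C)C(C)C | intermediate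
9 | propan-2-ol | CC(C)O | starting material
10 | trichloroethylene | ClC=C(Cl)Cl | starting material
11 | prenyl bromide | CC(C)=CCBr | starting material
12 | (E)-1,2-dichlorovinyl isopropyl ether | CC(C)O/C(Cl)=C\Cl | intermediate (not isolated)
13 | lithium isopropoxyacetylide | CC(C)OC#C[Li] | intermediate (not isolated)
14 | 1-isopropoxy-5-methylhex-4-en-1-yne | CC(C)OC#CCC=C(C)C | intermediate
15 | 4,4-dichloro-3-isopropoxy-2-(3-methylbut-2-en-1-yl)cyclobut-2-en-1-one | CC(C)OC1=C(CC=C(C)C)C(=O)C1(Cl)Cl | intermediate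
16 | 4-chloro-3-isopropoxy-2-(3-methylbut-2-en-1-yl)cyclobut-2-en-1-one (racemic) | CC(C)OC1=C(CC=C(C)C)C(=O)C1Cl | intermediate (not isolated)
17 | 3-isopropoxy-2-(3-methylbut-2-en-1-yl)cyclobut-2-en-1-one | CC(C)OC1=C(CC=C(C)C)C(=O)C1 | intermediate
18 | 3-isopropoxy-2-(3-methylbut-2-en-1-yl)buta-1,3-dien-1-one (vinylketene) | C=C(OC(C)C)C(CC=C(C)C)=C=O | intermediate (not isolated)
19 | 2-[(S)-2-(tert-butyldimethylsilyloxy)-3-methylbut-3-en-1-yl]-4-(1-isopropoxyvinyl)-4-(3-methylbut-2-en-1-yl)-3-(triisopropylsilyloxy)cyclobut-2-en-1-one (both epimers at C4) | C=C(C)[C@@H](O[Si](C)(C)C(C)(C)C)CC1=C(O[Si](C(C)C)(C(C)C)C(C)C)C(CC=C(C)C)(C(=C)OC(C)C)C1=O | intermediate (not isolated)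
20 | dienylketene from 19 (ketene and isopropoxyvinyl groups cis on the central double bond) | C=C(C)[C@@H](O[Si](C)(C)C(C)(C)C)CC(=C=O)/C(O[Si](C(C)C)(C(C)C)C(C)C)=C(/CC=C(C)C)C(=C)OC(C)C | intermediate (not isolated)
21 | 2-[(S)-2-(tert-butyldimethylsilyloxy)-3-methylbut-3-en-1-yl]-5-isopropoxy-4-(3-methylbut-2-en-1-yl)-3-(triisopropylsilyloxy)cyclohexa-2,4-dien-1-one | C=C(C)[C@@H](O[Si](C)(C)C(C)(C)C)CC1=C(O[Si](C(C)C)(C(C)C)C(C)C)C(CC=C(C)C)=C(OC(C)C)CC1=O | intermediate (not isolated)
22 | (S)-2-[2-(tert-butyldimethylsilyloxy)-3-methylbut-3-en-1-yl]-5-isopropoxy-4-(3-methylbut-2-en-1-yl)-3-(triisopropylsilyloxy)phenol | C=C(C)[C@@H](O[Si](C)(C)C(C)(C)C)Cc1c(O)cc(OC(C)C)c(CC=C(C)C)c1O[Si](C(C)C)(C(C)C)C(C)C | intermediate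
23 | (S)-2-[2-(tert-butyldimethylsilyloxy)-3-methylbut-3-en-1-yl]-6-(hydroxymethyl)-5-isopropoxy-4-(3-methylbut-2-en-1-yl)-3-(triisopropylsilyloxy)phenol | C=C(C)[C@@H](O[Si](C)(C)C(C)(C)C)Cc1c(O)c(CO)c(OC(C)C)c(CC=C(C)C)c1O[Si](C(C)C)(C(C)C)C(C)C | intermediate (not isolated)
24 | (S)-3-[2-(tert-butyldimethylsilyloxy)-3-methylbut-3-en-1-yl]-2-hydroxy-6-isopropoxy-5-(3-methylbut-2-en-1-yl)-4-(triisopropylsilyloxy)benzaldehyde | C=C(C)[C@@H](O[Si](C)(C)C(C)(C)C)Cc1c(O)c(C=O)c(OC(C)C)c(CC=C(C)C)c1O[Si](C(C)C)(C(C)C)C(C)C | intermediate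
25 | 4-(tert-butyldimethylsilyloxy)benzaldehyde | O=Cc1ccc(O[Si](C)(C)C(C)(C)C)cc1 | starting material
26 | [4-(tert-butyldimethylsilyloxy)phenyl]methanol | OCc1ccc(O[Si](C)(C)C(C)(C)C)cc1 | intermediate
27 | tert-butyl[4-(chloromethyl)phenoxy]dimethylsilane | ClCc1ccc(O[Si](C)(C)C(C)(C)C)cc1 | intermediate
28 | 4-(tert-butyldimethylsilyloxy)benzylmagnesium chloride | Cl[Mg]Cc1ccc(O[Si](C)(C)C(C)(C)C)cc1 | intermediate (not isolated)
29 | 1-aryl-2-[4-(tert-butyldimethylsilyloxy)phenyl]ethan-1-ol from 24 (both epimers at the new carbinol) | C=C(C)[C@@H](O[Si](C)(C)C(C)(C)C)Cc1c(O)c(C(O)Cc2ccc(O[Si](C)(C)C(C)(C)C)cc2)c(OC(C)C)c(CC=C(C)C)c1O[Si](C(C)C)(C(C)C)C(C)C | intermediate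
30 | (S)-1-{3-[2-(tert-butyldimethylsilyloxy)-3-methylbut-3-en-1-yl]-2-hydroxy-6-isopropoxy-5-(3-methylbut-2-en-1-yl)-4-(triisopropylsilyloxy)phenyl}-2-[4-(tert-butyldimethylsilyloxy)phenyl]ethan-1-one | C=C(C)[C@@H](O[Si](C)(C)C(C)(C)C)Cc1c(O)c(C(=O)Cc2ccc(O[Si](C)(C)C(C)(C)C)cc2)c(OC(C)C)c(CC=C(C)C)c1O[Si](C(C)C)(C(C)C)C(C)C | intermediate
31 | 3-(dimethylamino)-2-aryl enaminone of 30 | C=C(C)[C@@H](O[Si](C)(C)C(C)(C)C)Cc1c(O)c(C(=O)C(=CN(C)C)c2ccc(O[Si](C)(C)C(C)(C)C)cc2)c(OC(C)C)c(CC=C(C)C)c1O[Si](C(C)C)(C(C)C)C(C)C | intermediate (not isolated)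
32 | (S)-8-[2-(tert-butyldimethylsilyloxy)-3-methylbut-3-en-1-yl]-3-[4-(tert-butyldimethylsilyloxy)phenyl]-5-isopropoxy-6-(3-methylbut-2-en-1-yl)-7-(triisopropylsilyloxy)-4H-chromen-4-one | C=C(C)[C@@H](O[Si](C)(C)C(C)(C)C)Cc1c(O[Si](C(C)C)(C(C)C)C(C)C)c(CC=C(C)C)c(OC(C)C)c2c(=O)c(-c3ccc(O[Si](C)(C)C(C)(C)C)cc3)coc12 | intermediate
33 | 5-O-dichloroboryl chelate of 34 | C=C(C)[C@@H](O[Si](C)(C)C(C)(C)C)Cc1c(O[Si](C(C)C)(C(C)C)C(C)C)c(CC=C(C)C)c(OB(Cl)Cl)c2c(=O)c(-c3ccc(O[Si](C)(C)C(C)(C)C)cc3)coc12 | intermediate (not isolated)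
34 | (S)-8-[2-(tert-butyldimethylsilyloxy)-3-methylbut-3-en-1-yl]-3-[4-(tert-butyldimethylsilyloxy)phenyl]-5-hydroxy-6-(3-methylbut-2-en-1-yl)-7-(triisopropylsilyloxy)-4H-chromen-4-one | C=C(C)[C@@H](O[Si](C)(C)C(C)(C)C)Cc1c(O[Si](C(C)C)(C(C)C)C(C)C)c(CC=C(C)C)c(O)c2c(=O)c(-c3ccc(O[Si](C)(C)C(C)(C)C)cc3)coc12 | intermediate
35 | (S)-5,7-dihydroxy-8-(2-hydroxy-3-methylbut-3-en-1-yl)-3-(4-hydroxyphenyl)-6-(3-methylbut-2-en-1-yl)-4H-chromen-4-one | C=C(C)[C@@H](O)Cc1c(O)c(CC=C(C)C)c(O)c2c(=O)c(-c3ccc(O)cc3)coc12 | target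

**Step count and risks**

Total: 15 steps. Longest linear sequence: 10 steps (1–3, 7, 8, 11–15; the cyclobutenone branch 4–6, 7, 8, 11–15 is equally long).

Steps most likely to fail:

1. Step 7. The push–pull cyclobutenone may open too slowly, so that the siloxyalkyne is lost to a 1,3-silyl shift (silylketene) or to hydrolysis before it is trapped, and the product phenol may be acylated by unreacted vinylketene. The fallback makes the same vinylketene at or below room temperature by 1,4-dehydrochlorination instead of ring opening. It sets out from prenyl bromide 11 and siloxyalkyne 8 and returns to the route at phenol 22. Commercial ethyl acetoacetate is C-alkylated with 11 (K2CO3, acetone) to ethyl 2-acetyl-5-methylhex-4-enoate F1. O-Alkylation with isopropyl tosylate (Cs2CO3, DMF) gives the enol ether ethyl 3-isopropoxy-2-(3-methylbut-2-en-1-yl)but-2-enoate F2. Saponification (LiOH, THF–H2O) gives 3-isopropoxy-2-(3-methylbut-2-en-1-yl)but-2-enoic acid F3, and oxalyl chloride with catalytic DMF gives the acid chloride F4. Slow addition of Et3N to F4 and 8 in CH2Cl2 at 0 °C removes HCl across the γ-methyl group and the carbonyl to form 18, which is trapped as 19. Warming in toluene to 80 °C then takes 19 through 20 and 21 to 22.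

2. Step 14. The prenyl double bond may be protonated or hydrochlorinated during the quench and captured by the freed 5-hydroxyl (chroman formation), and silyl ethers may be lost or the allylic silyl ether ionised under the Lewis acid. The fallback exchanges the silyl ethers for acetates before the Lewis acid is used. It sets out from 32 and returns at the target 35. Buffered TBAF (AcOH, THF) gives the 5-O-isopropyl triol (S)-7-hydroxy-8-(2-hydroxy-3-methylbut-3-en-1-yl)-3-(4-hydroxyphenyl)-5-isopropoxy-6-(3-methylbut-2-en-1-yl)-4H-chromen-4-one F5. Ac2O, pyridine and DMAP give its triacetate F6. BCl3 in CH2Cl2 at −78 °C then acts on a substrate whose O7 is deactivated and non-nucleophilic, passing through the dichloroboron chelate F7 to the 5-hydroxy triacetate F8. K2CO3 in MeOH at 0 °C removes the acetates to give 35.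

3. Step 5. Dichloroketene may also add to the trisubstituted prenyl double bond, and zinc chloride may promote hydration or oligomerisation of the ynol ether. The fallback sets out from 14 and returns at 17. Parent ketene, generated by pyrolysis of acetone in a ketene lamp, is passed into 14 in CH2Cl2 at 0 °C. Ketene does not add to unactivated alkenes and no Lewis acid or reduction is involved, so 17 is reached in one operation and 15, 16 and step 6 are bypassed.

**Further compounds**

F1 | step 7 | ethyl 2-acetyl-5-methylhex-4-enoate (racemic) | CCOC(=O)C(CC=C(C)C)C(C)=O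
F2 | step 7 | ethyl 3-isopropoxy-2-(3-methylbut-2-en-1-yl)but-2-enoate (mixture of double-bond isomers) | CCOC(=O)C(CC=C(C)C)=C(C)OC(C)C
F3 | step 7 | 3-isopropoxy-2-(3-methylbut-2-en-1-yl)but-2-enoic acid | OC(=O)C(CC=C(C)C)=C(C)OC(C)C
F4 | step 7 | 3-isopropoxy-2-(3-methylbut-2-en-1-yl)but-2-enoyl chloride | ClC(=O)C(CC=C(C)C)=C(C)OC(C)C
F5 | step 14 | (S)-7-hydroxy-8-(2-hydroxy-3-methylbut-3-en-1-yl)-3-(4-hydroxyphenyl)-5-isopropoxy-6-(3-methylbut-2-en-1-yl)-4H-chromen-4-one | C=C(C)[C@@H](O)Cc1c(O)c(CC=C(C)C)c(OC(C)C)c2c(=O)c(-c3ccc(O)cc3)coc12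
F6 | step 14 | triacetate of F5 (7-O, 4′-O and side-chain O) | C=C(C)[C@@H](OC(C)=O)Cc1c(OC(C)=O)c(CC=C(C)C)c(OC(C)C)c2c(=O)c(-c3ccc(OC(C)=O)cc3)coc12
F7 | step 14 | 5-O-dichloroboryl chelate of F8 | C=C(C)[C@@H](OC(C)=O)Cc1c(OC(C)=O)c(CC=C(C)C)c(OB(Cl)Cl)c2c(=O)c(-c3ccc(OC(C)=O)cc3)coc12
F8 | step 14 | 5-hydroxy triacetate (7-O, 4′-O and side-chain O acetylated) | C=C(C)[C@@H](OC(C)=O)Cc1c(OC(C)=O)c(CC=C(C)C)c(O)c2c(=O)c(-c3ccc(OC(C)=O)cc3)coc12
F0 | step 5 | none | none
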